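The depside is not disconnected at its ester; the hindered aryl ester between ring A O4 and the ring B carboxyl on C1 is made early, on a simple enoate, and ring B is then built around it. One photochemical benzannulation of a diazo enone with a silyl ynol ether creates four ring B bonds (C2–C3, C3–C4, C5–C6, C1–C6). It exploits the meta-dioxygenated pattern of ring B, with the C4 and C6 oxygens flanking the C5 methyl, and leaves C3 as CH for late chlorination. The precursor is the (E)-α′-diazo enone ester of methyl orsellinate, its free ring A phenol masked as a methoxymethyl ether.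

Key step: step 6

Remark: ring B is numbered as in the target (C1 carries the carboxyl, C2 methyl, C3 chlorine, C4 hydroxyl, C5 methyl, C6 hydroxyl) and ring A as in methyl orsellinate (C1 ester, C2 hydroxyl, C4 depside oxygen, C6 methyl). The target has no stereocentre, and the two chiral intermediates of the key step are racemic.

**Step 1**
Reactants: 1 methyl orsellinate (methyl 2,4-dihydroxy-6-methylbenzoate); 2 bromoacetyl bromide
Product: 3 3-hydroxy-4-(methoxycarbonyl)-5-methylphenyl bromoacetate
Conditions: pyridine (1.05 equiv), CH2Cl2, −20 to 0 °C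
Reagents that add atoms: none
Why: Phenol O-acylation by an acyl bromide; the ring A C2 hydroxyl is hydrogen-bonded to the neighbouring ester carbonyl, so one equivalent of acyl bromide should react only at the C4 hydroxyl.

**Step 2**
Reactants: 3 3-hydroxy-4-(methoxycarbonyl)-5-methylphenyl bromoacetate; 4 butane-2,3-dione
Product: 7 3-hydroxy-4-(methoxycarbonyl)-5-methylphenyl (E)-3-methyl-4-oxopent-2-enoate, via phosphonium bromide 5 (not isolated), via phosphorus ylide 6 (not isolated)
Conditions: PPh3, CH2Cl2, rt; then butane-2,3-dione (3 equiv), Et3N, 0 °C to rt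
Reagents that add atoms: none
Why: Quaternization of PPh3 by the α-bromo ester, deprotonation to the ester-stabilized ylide and Wittig olefination of one carbonyl of the activated 1,2-diketone; a stabilized ylide should give the E alkene (ester trans to acetyl), and the excess diketone plus the low reactivity of the enone product should stop the reaction at mono-olefination.

**Step 3**
Reactants: 7 3-hydroxy-4-(methoxycarbonyl)-5-methylphenyl (E)-3-methyl-4-oxopent-2-enoate
Product: 8 3-(methoxymethoxy)-4-(methoxycarbonyl)-5-methylphenyl (E)-3-methyl-4-oxopent-2-enoate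
Conditions: MOMCl (3 equiv), i-Pr2NEt (4 equiv), CH2Cl2, 0 °C to rt
Reagents that add atoms: chloromethyl methyl ether, COCCl
Why: Methoxymethyl ether formation by O-alkylation of the phenol under a hindered, non-nucleophilic amine, which should leave the aryl ester and the enone untouched; the ether later prevents ketene capture and keeps ring A deactivated during chlorination.

**Step 4**
Reactants: 8 3-(methoxymethoxy)-4-(methoxycarbonyl)-5-methylphenyl (E)-3-methyl-4-oxopent-2-enoate
Product: 10 3-(methoxymethoxy)-4-(methoxycarbonyl)-5-methylphenyl (E)-5-diazo-3-methyl-4-oxopent-2-enoate, via trifluoroacetyl diketone 9 (not isolated)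
Conditions: LiN(SiMe3)2, THF, −78 °C; CF3CO2CH2CF3; aq HCl work-up; then MsN3, Et3N, H2O, MeCN, rt
Reagents that add atoms: methanesulfonyl azide, CS(=O)(=O)N=[N+]=[N-]
Why: Detrifluoroacetylative diazo transfer (Regitz-type transfer to an activated 1,3-diketone): kinetic enolization of the acetyl methyl group, Claisen trifluoroacetylation to 9, then azide transfer with loss of the trifluoroacetyl group; this is the standard mild entry to α′-diazo enones and avoids diazomethane, which would add to the electron-poor alkene.

**Step 5**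
Reactants: 11 ethyl acetate
Product: 14 triisopropyl(prop-1-yn-1-yloxy)silane [1-(triisopropylsilyloxy)propyne], via lithium dibromoenolate 12 (not isolated), via lithium propynolate 13 (not isolated)
Conditions: CH2Br2, LiTMP (lithium 2,2,6,6-tetramethylpiperidide), THF, −78 °C; LiN(SiMe3)2; n-BuLi, −78 °C to rt; i-Pr3SiCl, 0 °C
Reagents that add atoms: dibromomethane, BrCBr; chlorotriisopropylsilane, CC(C)[Si](Cl)(C(C)C)C(C)C
Why: Kowalski ester homologation stopped at the ynolate: LiCHBr2 adds to the ester, the dibromo ketone enolate 12 undergoes bromine–lithium exchange and 1,2-shift of methyl to ynolate 13, and the bulky silyl chloride should silylate 13 on oxygen.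

**Step 6**
Reactants: 10 3-(methoxymethoxy)-4-(methoxycarbonyl)-5-methylphenyl (E)-5-diazo-3-methyl-4-oxopent-2-enoate; 14 triisopropyl(prop-1-yn-1-yloxy)silane
Product: 19 3-(methoxymethoxy)-4-(methoxycarbonyl)-5-methylphenyl 2-hydroxy-3,6-dimethyl-4-[(triisopropylsilyl)oxy]benzoate, via vinylketene 15 (not isolated), via vinylcyclobutenone 16 (not isolated), via dienylketene 17 (not isolated), via cyclohexadienone 18 (not isolated)
Conditions: 14 (2 equiv), hν (medium-pressure Hg lamp, Pyrex filter, λ > 300 nm), ClCH2CH2Cl, rt; then 80 °C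
Reagents that add atoms: none
Why: Light expels N2 from 10 and the alkenyl group migrates to the carbene carbon (Wolff rearrangement, C2–C3 bond) to give vinylketene 15, whose ketene carbon is attacked by the methyl-bearing carbon of ynol ether 14 in a (2+2) cycloaddition that forms cyclobutenone 16 (C5–C6 and C3–C4 bonds). Warming opens 16 by a four-electron electrocyclic reaction to dienylketene 17, which closes ring B by a six-electron disrotatory electrocyclization (C1–C6 bond) to cyclohexadienone 18, and enolization then gives phenol 19. The closest known reaction type is the diazo ketone variant of the Danheiser benzannulation, established for α′-diazo enones with silyl ynol ethers. No stereocentre is created in 19, since the sp3 carbons of 16 and 18 become aromatic, and the E enoate only keeps the aryl ester on the outside of the closing triene and away from the ketene. The step needs regiocontrol in the ketene–alkyne addition, and the matched polarity of the two partners (nucleophilic methyl-bearing alkyne carbon to the ketene carbonyl carbon) secures it, placing OSi on C4, methyl on C5 and the new hydroxyl on C6 with C3 left as CH. The aryl ester and the ring A acetal are spectators, and Pyrex-filtered light should keep the ester clear of photo-Fries cleavage.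

**Step 7**
Reactants: 19 3-(methoxymethoxy)-4-(methoxycarbonyl)-5-methylphenyl 2-hydroxy-3,6-dimethyl-4-[(triisopropylsilyl)oxy]benzoate
Product: 20 3-(methoxymethoxy)-4-(methoxycarbonyl)-5-methylphenyl 2,4-dihydroxy-3,6-dimethylbenzoate
Conditions: Bu4NF, AcOH, THF, 0 °C
Reagents that add atoms: none
Why: Fluoride cleavage of an aryl silyl ether; the acetic acid buffer keeps the liberated phenol protonated so that the depside ester and the methyl ester should not be attacked, and the ring A acetal is inert to fluoride.

**Step 8**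
Reactants: 20 3-(methoxymethoxy)-4-(methoxycarbonyl)-5-methylphenyl 2,4-dihydroxy-3,6-dimethylbenzoate
Product: 21 3-(methoxymethoxy)-4-(methoxycarbonyl)-5-methylphenyl 3-chloro-4,6-dihydroxy-2,5-dimethylbenzoate
Conditions: NCS (1.0 equiv), MeCN, 0 °C to rt
Reagents that add atoms: N-chlorosuccinimide, O=C1CCC(=O)N1Cl
Why: Electrophilic aromatic chlorination; C3 is the only unsubstituted carbon of ring B and lies ortho to the C4 hydroxyl and para to the C6 hydroxyl, whereas ring A has no free phenol and is deactivated by its ester and acyloxy groups.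

**Step 9**
Reactants: 21 3-(methoxymethoxy)-4-(methoxycarbonyl)-5-methylphenyl 3-chloro-4,6-dihydroxy-2,5-dimethylbenzoate
Product: 22 3-hydroxy-4-(methoxycarbonyl)-5-methylphenyl 3-chloro-4,6-dihydroxy-2,5-dimethylbenzoate (CNP0171762.0)
Conditions: 3 M aq HCl, THF, 40 °C
Reagents that add atoms: none
Why: Acid hydrolysis of the methoxymethyl acetal; the hindered depside ester and the methyl ester should survive dilute aqueous acid at this temperature.

**Compound list**

1 | methyl orsellinate (methyl 2,4-dihydroxy-6-methylbenzoate) | COC(=O)c1c(C)cc(O)cc1O | starting material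
2 | bromoacetyl bromide | BrCC(=O)Br | starting material
3 | 3-hydroxy-4-(methoxycarbonyl)-5-methylphenyl bromoacetate | COC(=O)c1c(C)cc(OC(=O)CBr)cc1O | intermediate
4 | butane-2,3-dione | CC(=O)C(C)=O | starting material
5 | {2-[3-hydroxy-4-(methoxycarbonyl)-5-methylphenoxy]-2-oxoethyl}triphenylphosphonium bromide (formed in the flask, step 2) | COC(=O)c1c(C)cc(OC(=O)C[P+](c2ccccc2)(c2ccccc2)c2ccccc2)cc1O.[Br-] | intermediate
6 | 3-hydroxy-4-(methoxycarbonyl)-5-methylphenyl (triphenylphosphoranylidene)acetate (formed in the flask, step 2) | COC(=O)c1c(C)cc(OC(=O)C=P(c2ccccc2)(c2ccccc2)c2ccccc2)cc1O | intermediate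
7 | 3-hydroxy-4-(methoxycarbonyl)-5-methylphenyl (E)-3-methyl-4-oxopent-2-enoate | CC(=O)/C(C)=C/C(=O)Oc1cc(C)c(C(=O)OC)c(O)c1 | intermediate
8 | 3-(methoxymethoxy)-4-(methoxycarbonyl)-5-methylphenyl (E)-3-methyl-4-oxopent-2-enoate | CC(=O)/C(C)=C/C(=O)Oc1cc(C)c(C(=O)OC)c(OCOC)c1 | intermediate
9 | 3-(methoxymethoxy)-4-(methoxycarbonyl)-5-methylphenyl (E)-7,7,7-trifluoro-3-methyl-4,6-dioxohept-2-enoate (formed in the flask, step 4; drawn as the diketo form) | O=C(CC(=O)C(F)(F)F)/C(C)=C/C(=O)Oc1cc(C)c(C(=O)OC)c(OCOC)c1 | intermediate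
10 | 3-(methoxymethoxy)-4-(methoxycarbonyl)-5-methylphenyl (E)-5-diazo-3-methyl-4-oxopent-2-enoate | [N-]=[N+]=CC(=O)/C(C)=C/C(=O)Oc1cc(C)c(C(=O)OC)c(OCOC)c1 | intermediate
11 | ethyl acetate | CCOC(C)=O | starting material
12 | lithium 1,1-dibromoprop-1-en-2-olate (formed in the flask, step 5) | [Li+].[O-]C(C)=C(Br)Br | intermediate
13 | lithium prop-1-yn-1-olate (formed in the flask, step 5) | [Li+].[O-]C#CC | intermediate
14 | triisopropyl(prop-1-yn-1-yloxy)silane | CC#CO[Si](C(C)C)(C(C)C)C(C)C | intermediate
15 | 3-(methoxymethoxy)-4-(methoxycarbonyl)-5-methylphenyl (2E)-3-methyl-5-oxopenta-2,4-dienoate (vinylketene, formed in the flask, step 6) | O=C=C/C(C)=C/C(=O)Oc1cc(C)c(C(=O)OC)c(OCOC)c1 | intermediate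
16 | 3-(methoxymethoxy)-4-(methoxycarbonyl)-5-methylphenyl (E)-3-{3-methyl-4-oxo-2-[(triisopropylsilyl)oxy]cyclobut-2-en-1-yl}but-2-enoate (racemic, formed in the flask, step 6) | CC1=C(O[Si](C(C)C)(C(C)C)C(C)C)C(/C(C)=C/C(=O)Oc2cc(C)c(C(=O)OC)c(OCOC)c2)C1=O | intermediate
17 | 3-(methoxymethoxy)-4-(methoxycarbonyl)-5-methylphenyl (2E,4E)-3,6-dimethyl-7-oxo-5-[(triisopropylsilyl)oxy]hepta-2,4,6-trienoate (ketene and enoate arm cis on the central double bond; formed in the flask, step 6) | O=C=C(C)/C(O[Si](C(C)C)(C(C)C)C(C)C)=C\C(C)=C\C(=O)Oc1cc(C)c(C(=O)OC)c(OCOC)c1 | intermediate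
18 | 3-(methoxymethoxy)-4-(methoxycarbonyl)-5-methylphenyl 2,5-dimethyl-6-oxo-4-[(triisopropylsilyl)oxy]cyclohexa-2,4-diene-1-carboxylate (racemic, formed in the flask, step 6) | CC1=C(O[Si](C(C)C)(C(C)C)C(C)C)C=C(C)C(C(=O)Oc2cc(C)c(C(=O)OC)c(OCOC)c2)C1=O | intermediate
19 | 3-(methoxymethoxy)-4-(methoxycarbonyl)-5-methylphenyl 2-hydroxy-3,6-dimethyl-4-[(triisopropylsilyl)oxy]benzoate (ring B: C4 silyl ether, C6 hydroxyl, C3 unsubstituted) | COC(=O)c1c(C)cc(OC(=O)c2c(C)cc(O[Si](C(C)C)(C(C)C)C(C)C)c(C)c2O)cc1OCOC | intermediate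
20 | 3-(methoxymethoxy)-4-(methoxycarbonyl)-5-methylphenyl 2,4-dihydroxy-3,6-dimethylbenzoate | COC(=O)c1c(C)cc(OC(=O)c2c(C)cc(O)c(C)c2O)cc1OCOC | intermediate
21 | 3-(methoxymethoxy)-4-(methoxycarbonyl)-5-methylphenyl 3-chloro-4,6-dihydroxy-2,5-dimethylbenzoate | COC(=O)c1c(C)cc(OC(=O)c2c(C)c(Cl)c(O)c(C)c2O)cc1OCOC | intermediate
22 | 3-hydroxy-4-(methoxycarbonyl)-5-methylphenyl 3-chloro-4,6-dihydroxy-2,5-dimethylbenzoate (CNP0171762.0) | COC(=O)c1c(C)cc(OC(=O)c2c(C)c(Cl)c(O)c(C)c2O)cc1O | target

**Step count**

Total steps: 9. Longest linear sequence: 8 steps (steps 1–4 and 6–9, from 1 to 22); step 5 is a one-step branch.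

**Steps most likely to fail**

Step 6. The risks are:
- Light-driven scission of the aryl ester could compete with the Wolff rearrangement.
- E-to-Z isomerization of the enoate could let the ketene close onto the ester carbonyl oxygen instead of meeting the alkyne.
- The ketene could be captured by the phenol that is being formed.
- The sequence could stall at the cyclobutenone stage.

The fallback abandons the annulation for a classical depside esterification; it sets out from 1 and comes back at 22. Purchased methyl 2,4-dihydroxy-3,6-dimethylbenzoate F1 would be chlorinated at its only free ring carbon (NCS, MeCN) to methyl 3-chloro-4,6-dihydroxy-2,5-dimethylbenzoate F2. Benzylation (BnBr, K2CO3, DMF, 60 °C) would give methyl 4,6-bis(benzyloxy)-3-chloro-2,5-dimethylbenzoate F3, and saponification (KOH, aqueous DMSO, 100 °C) would give 4,6-bis(benzyloxy)-3-chloro-2,5-dimethylbenzoic acid F4. F4 and 1 would be joined with (CF3CO)2O in toluene, a mixed-anhydride esterification that reacts at the ring A C4 hydroxyl, to give 3-hydroxy-4-(methoxycarbonyl)-5-methylphenyl 4,6-bis(benzyloxy)-3-chloro-2,5-dimethylbenzoate F5. Hydrogenolysis of both benzyl ethers (H2, Pd/C, EtOAc, rt, stopped after two equivalents of hydrogen) would give 22.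

Step 4. During enolization, acyl transfer from the activated aryl ester to the amide base or to the enolate, or deprotonation at the allylic methyl group, could compete with trifluoroacetylation. The fallback carries out the diazo transfer before ring A is attached; it sets out from 4, uses 1 as coupling partner and comes back at 10. Wittig reaction of 4 with methyl (triphenylphosphoranylidene)acetate would give methyl (E)-3-methyl-4-oxopent-2-enoate F6. The same trifluoroacetylation, through methyl (E)-7,7,7-trifluoro-3-methyl-4,6-dioxohept-2-enoate F7 (used crude), and azide transfer would give methyl (E)-5-diazo-3-methyl-4-oxopent-2-enoate F8. Saponification (LiOH, THF/H2O, 0 °C) would give (E)-5-diazo-3-methyl-4-oxopent-2-enoic acid F9. Carbodiimide esterification with 1 (EDC·HCl, catalytic DMAP, CH2Cl2) would give 3-hydroxy-4-(methoxycarbonyl)-5-methylphenyl (E)-5-diazo-3-methyl-4-oxopent-2-enoate F10, and methoxymethylation as in step 3 would give 10.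

Step 2. The ylide could be acylated by the aryl ester of a second molecule, or the amine base could trigger acyl migration through the phenoxide, before the olefination is complete. The fallback makes the enone acid first and esterifies afterwards; it sets out from 4, uses 1 as coupling partner and comes back at 7. Wittig reaction of 4 with tert-butyl (triphenylphosphoranylidene)acetate would give tert-butyl (E)-3-methyl-4-oxopent-2-enoate F11. Cleavage with CF3CO2H in CH2Cl2 would give (E)-3-methyl-4-oxopent-2-enoic acid F12, and Steglich esterification with 1 (DCC, catalytic DMAP, CH2Cl2, 0 °C) at the C4 hydroxyl would give 7.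

**Further compounds**

F1 | step 6 | methyl 2,4-dihydroxy-3,6-dimethylbenzoate (purchased) | COC(=O)c1c(C)cc(O)c(C)c1O
F2 | step 6 | methyl 3-chloro-4,6-dihydroxy-2,5-dimethylbenzoate | COC(=O)c1c(C)c(Cl)c(O)c(C)c1O
F3 | step 6 | methyl 4,6-bis(benzyloxy)-3-chloro-2,5-dimethylbenzoate | COC(=O)c1c(C)c(Cl)c(OCc2ccccc2)c(C)c1OCc1ccccc1
F4 | step 6 | 4,6-bis(benzyloxy)-3-chloro-2,5-dimethylbenzoic acid | OC(=O)c1c(C)c(Cl)c(OCc2ccccc2)c(C)c1OCc1ccccc1
F5 | step 6 | 3-hydroxy-4-(methoxycarbonyl)-5-methylphenyl 4,6-bis(benzyloxy)-3-chloro-2,5-dimethylbenzoate | COC(=O)c1c(C)cc(OC(=O)c2c(C)c(Cl)c(OCc3ccccc3)c(C)c2OCc2ccccc2)cc1O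
F6 | step 4 | methyl (E)-3-methyl-4-oxopent-2-enoate | CC(=O)/C(C)=C/C(=O)OC
F7 | step 4 | methyl (E)-7,7,7-trifluoro-3-methyl-4,6-dioxohept-2-enoate | O=C(CC(=O)C(F)(F)F)/C(C)=C/C(=O)OC
F8 | step 4 | methyl (E)-5-diazo-3-methyl-4-oxopent-2-enoate | [N-]=[N+]=CC(=O)/C(C)=C/C(=O)OC
F9 | step 4 | (E)-5-diazo-3-methyl-4-oxopent-2-enoic acid | [N-]=[N+]=CC(=O)/C(C)=C/C(=O)O
F10 | step 4 | 3-hydroxy-4-(methoxycarbonyl)-5-methylphenyl (E)-5-diazo-3-methyl-4-oxopent-2-enoate | [N-]=[N+]=CC(=O)/C(C)=C/C(=O)Oc1cc(C)c(C(=O)OC)c(O)c1
F11 | step 2 | tert-butyl (E)-3-methyl-4-oxopent-2-enoate | CC(=O)/C(C)=C/C(=O)OC(C)(C)C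
F12 | step 2 | (E)-3-methyl-4-oxopent-2-enoic acid | CC(=O)/C(C)=C/C(=O)O
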